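**Retrosynthetic overview**
1. Target ⇐ its 3',5'-dibromo analogue: both B-ring hydroxyls are carried as C–Br bonds and unveiled last by borylation/oxidation, so no protecting group is needed.
2. Ring C (O1–C2 bond) ⇐ a 2'-hydroxy-α-methoxychalcone by oxidative cyclisation; the C3–OMe group is already in place.
3. Key cut: the hexasubstituted A ring is cut at C4a–C4 and C8a–O1, back to C2v-symmetric 3,4,5,6-tetramethoxybenzyne (C5–C8 all OMe, aryne bond C4a≡C8a). The aryne inserts into the O–C(acyl) bond of (Z)-3-(3,5-dibromo-4-methoxyphenyl)-2-methoxyacrylic acid, which joins both halves and completes the A ring with no regiochemical question.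
4. Aryne precursor (2-silylaryl triflate) ⇐ 1,2,3,4-tetramethoxybenzene in three steps; the acid ⇐ 3,5-dibromo-4-methoxybenzaldehyde and methyl methoxyacetate in one step.
5. Ring order: rings A and B are bought as arenes; ring C is closed in the penultimate step.

Key step: step 5

Remark on the chemistry: the target is a planar, achiral flavone with no stereocentre, so no enantioselective step is required; the only stereodescriptors in the route are the Z alkenes of the cinnamate and chalcone intermediates, which disappear on ring closure.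

**Step 1**
Reactants: 1 1,2,3,4-tetramethoxybenzene
Product: 4 2,3,4,5-tetramethoxyphenol, via (2,3,4,5-tetramethoxyphenyl)lithium 2 (not isolated), via dimethyl (2,3,4,5-tetramethoxyphenyl)boronate 3 (not isolated)
Conditions: n-BuLi, TMEDA, THF, 0 °C to rt; B(OMe)3, -78 °C to rt; then AcOH, 30% aq. H2O2, 0 °C to rt
Reagents that add atoms: hydrogen peroxide, OO
Why: Directed ortho-metalation at one of the two equivalent C–H positions next to a methoxy group gives 2, which is borylated to 3 and oxidised (C–B to C–O) to the phenol, a standard lithiation/borylation/oxidation sequence.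

**Step 2**
Reactants: 4 2,3,4,5-tetramethoxyphenol
Product: 5 2-bromo-3,4,5,6-tetramethoxyphenol
Conditions: NBS (1.0 equiv), CH2Cl2, -78 to 0 °C, dark
Reagents that add atoms: N-bromosuccinimide, O=C1CCC(=O)N1Br
Why: Electrophilic aromatic bromination ortho to the phenol at the only unsubstituted ring carbon; one equivalent of NBS at low temperature under anhydrous conditions should limit oxidation of the electron-rich phenol to a quinone.

**Step 3**
Reactants: 5 2-bromo-3,4,5,6-tetramethoxyphenol
Product: 8 3,4,5,6-tetramethoxy-2-(trimethylsilyl)phenyl trifluoromethanesulfonate, via (2-bromo-3,4,5,6-tetramethoxyphenoxy)trimethylsilane 6 (not isolated), via lithium 3,4,5,6-tetramethoxy-2-(trimethylsilyl)phenolate 7 (not isolated)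
Conditions: HMDS, THF, 70 °C, then evaporate; n-BuLi, THF, -100 to -78 °C; Tf2O, -100 °C to rt
Reagents that add atoms: hexamethyldisilazane, C[Si](C)(C)N[Si](C)(C)C; trifluoromethanesulfonic anhydride, O=S(=O)(OS(=O)(=O)C(F)(F)F)C(F)(F)F
Why: Standard one-pot preparation of a 2-silylaryl triflate aryne precursor: O-silylation, bromine–lithium exchange with 1,3 O-to-C silyl shift (retro-Brook rearrangement) to phenolate 7, then O-triflation.

**Step 4**
Reactants: 9 3,5-dibromo-4-methoxybenzaldehyde; 10 methyl methoxyacetate
Product: 12 (Z)-3-(3,5-dibromo-4-methoxyphenyl)-2-methoxyacrylic acid, via methyl (Z)-3-(3,5-dibromo-4-methoxyphenyl)-2-methoxyacrylate 11 (not isolated)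
Conditions: NaOMe, MeOH, 0 °C to reflux; then 2 M aq. NaOH, 60 °C; then 2 M HCl to pH 2
Reagents that add atoms: sodium hydroxide, [Na+].[OH-]
Why: Aldol condensation of the ester enolate of 10 with the non-enolisable aldehyde 9 and E1cB dehydration should give the thermodynamically preferred Z α-methoxycinnamate (aryl trans to the carboxyl group), which is saponified in the same pot; the alkene geometry has no consequence because C2–C3 is re-formed in step 6.

**Step 5**
Reactants: 8 3,4,5,6-tetramethoxy-2-(trimethylsilyl)phenyl trifluoromethanesulfonate (1.5 equiv); 12 (Z)-3-(3,5-dibromo-4-methoxyphenyl)-2-methoxyacrylic acid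
Product: 14 (Z)-3-(3,5-dibromo-4-methoxyphenyl)-1-(2-hydroxy-3,4,5,6-tetramethoxyphenyl)-2-methoxyprop-2-en-1-one, via 3,4,5,6-tetramethoxybenzyne 13 (not isolated)
Conditions: CsF (4 equiv), THF, 125 °C, sealed tube
Reagents that add atoms: none
Why: Fluoride removes the silyl group of 8 and expels triflate to give aryne 13; the caesium carboxylate of 12 adds through oxygen to one aryne carbon, and the resulting ortho aryl anion attacks the neighbouring ester carbonyl through a four-membered transition state that opens to the o-acylphenoxide (anionic 1,3 O-to-C acyl shift), so the aryne formally inserts into the O–C(acyl) bond and forms C8a–O1 and C4a–C4 in one operation. The closest known reaction type is the fluoride-mediated C–O insertion of arynes from 2-(trimethylsilyl)aryl triflates with carboxylic acids, α,β-unsaturated acids included, which gives o-hydroxyaryl ketones and chromanones. No ring is closed here (ring C is closed in step 6) and no stereocentre is formed; the Z alkene of 12 is carried over unchanged. The step needs regiocontrol in the aryne addition and needs the acyl shift to outrun protonation of the aryl anion: the first is moot because 13 is C2v-symmetric with OMe on all four remaining carbons, so either aryne carbon gives the same product, and the second is favoured by the high temperature, the aprotic medium and the excess of 8. Any part of 14 that has already closed by oxa-Michael addition to flavanone 15 is at the same oxidation level and converges in step 6.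

**Step 6**
Reactants: 14 (Z)-3-(3,5-dibromo-4-methoxyphenyl)-1-(2-hydroxy-3,4,5,6-tetramethoxyphenyl)-2-methoxyprop-2-en-1-one
Product: 16 2-(3,5-dibromo-4-methoxyphenyl)-3,5,6,7,8-pentamethoxy-4H-chromen-4-one, via 2-(3,5-dibromo-4-methoxyphenyl)-3,5,6,7,8-pentamethoxychroman-4-one 15 (not isolated)
Conditions: I2 (20 mol%), DMSO, 130 °C
Reagents that add atoms: none
Why: Iodine-catalysed oxidative cyclisation of a 2'-hydroxychalcone: 6-endo-trig oxa-Michael closure gives flavanone 15, α-iodination at C3 and loss of HI gives the flavone, and DMSO reoxidises HI to I2; the same reaction type is established for 2'-hydroxy-3',4',5',6'-tetramethoxychalcones.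

**Step 7**
Reactants: 16 2-(3,5-dibromo-4-methoxyphenyl)-3,5,6,7,8-pentamethoxy-4H-chromen-4-one
Product: 18 3',5'-dihydroxy-3,5,6,7,8,4'-hexamethoxyflavone (target), via 2-[4-methoxy-3,5-bis(4,4,5,5-tetramethyl-1,3,2-dioxaborolan-2-yl)phenyl]-3,5,6,7,8-pentamethoxy-4H-chromen-4-one 17 (not isolated)
Conditions: B2pin2 (3 equiv), Pd(dppf)Cl2 (10 mol%), KOAc, 1,4-dioxane, 90 °C; then THF, 30% aq. H2O2, 0 °C to rt
Reagents that add atoms: hydrogen peroxide, OO
Why: Miyaura borylation of the two equivalent aryl C–Br bonds followed by peroxide ipso-hydroxylation of the C–B bonds should convert both bromides into the 3'- and 5'-hydroxyls; the pyranone, the C3 enol ether and the aryl methyl ethers are inert to both stages.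

**Compound list**
1 | 1,2,3,4-tetramethoxybenzene | COc1ccc(OC)c(OC)c1OC | starting material
2 | (2,3,4,5-tetramethoxyphenyl)lithium | [Li]c1cc(OC)c(OC)c(OC)c1OC | intermediate (not isolated)
3 | dimethyl (2,3,4,5-tetramethoxyphenyl)boronate | COB(OC)c1cc(OC)c(OC)c(OC)c1OC | intermediate (not isolated)
4 | 2,3,4,5-tetramethoxyphenol | COc1cc(O)c(OC)c(OC)c1OC | intermediate
5 | 2-bromo-3,4,5,6-tetramethoxyphenol | COc1c(Br)c(O)c(OC)c(OC)c1OC | intermediate
6 | (2-bromo-3,4,5,6-tetramethoxyphenoxy)trimethylsilane | COc1c(Br)c(O[Si](C)(C)C)c(OC)c(OC)c1OC | intermediate (not isolated)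
7 | lithium 3,4,5,6-tetramethoxy-2-(trimethylsilyl)phenolate | [Li+].COc1c([Si](C)(C)C)c([O-])c(OC)c(OC)c1OC | intermediate (not isolated)
8 | 3,4,5,6-tetramethoxy-2-(trimethylsilyl)phenyl trifluoromethanesulfonate | COc1c([Si](C)(C)C)c(OS(=O)(=O)C(F)(F)F)c(OC)c(OC)c1OC | intermediate
9 | 3,5-dibromo-4-methoxybenzaldehyde | COc1c(Br)cc(C=O)cc1Br | starting material
10 | methyl methoxyacetate | COCC(=O)OC | starting material
11 | methyl (Z)-3-(3,5-dibromo-4-methoxyphenyl)-2-methoxyacrylate | COC(=O)/C(OC)=C/c1cc(Br)c(OC)c(Br)c1 | intermediate (not isolated)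
12 | (Z)-3-(3,5-dibromo-4-methoxyphenyl)-2-methoxyacrylic acid | OC(=O)/C(OC)=C/c1cc(Br)c(OC)c(Br)c1 | intermediate
13 | 3,4,5,6-tetramethoxybenzyne | COC1=C(OC)C(OC)=C(OC)C#C1 | intermediate (not isolated)
14 | (Z)-3-(3,5-dibromo-4-methoxyphenyl)-1-(2-hydroxy-3,4,5,6-tetramethoxyphenyl)-2-methoxyprop-2-en-1-one | COc1c(O)c(C(=O)/C(OC)=C/c2cc(Br)c(OC)c(Br)c2)c(OC)c(OC)c1OC | intermediate
15 | 2-(3,5-dibromo-4-methoxyphenyl)-3,5,6,7,8-pentamethoxychroman-4-one (racemic, cis/trans mixture at C2/C3) | COC1C(c2cc(Br)c(OC)c(Br)c2)Oc2c(OC)c(OC)c(OC)c(OC)c2C1=O | intermediate (not isolated)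
16 | 2-(3,5-dibromo-4-methoxyphenyl)-3,5,6,7,8-pentamethoxy-4H-chromen-4-one | COc1c(Br)cc(-c2oc3c(OC)c(OC)c(OC)c(OC)c3c(=O)c2OC)cc1Br | intermediate
17 | 2-[4-methoxy-3,5-bis(4,4,5,5-tetramethyl-1,3,2-dioxaborolan-2-yl)phenyl]-3,5,6,7,8-pentamethoxy-4H-chromen-4-one | COc1c(B2OC(C)(C)C(C)(C)O2)cc(-c2oc3c(OC)c(OC)c(OC)c(OC)c3c(=O)c2OC)cc1B1OC(C)(C)C(C)(C)O1 | intermediate (not isolated)
18 | 3',5'-dihydroxy-3,5,6,7,8,4'-hexamethoxyflavone | COc1c(O)cc(-c2oc3c(OC)c(OC)c(OC)c(OC)c3c(=O)c2OC)cc1O | target

**Step count and risks**
Total steps: 7. Longest linear sequence: 6 (steps 1, 2, 3, 5, 6, 7).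

Steps most likely to fail:

Step 5. After the carboxylate has added to the aryne, protonation of the aryl anion, or its conjugate addition to the acrylate β-carbon, may outrun the 1,3-acyl shift, so that the acyl group never reaches carbon. The fallback sets out from 4 and 9. C-acylation of 4 with methoxyacetic acid in BF3·OEt2 at 70 °C (O-acylation/Fries sequence, at the only free ring position) should give 1-(2-hydroxy-3,4,5,6-tetramethoxyphenyl)-2-methoxyethan-1-one F1. Claisen–Schmidt condensation of F1 with 9 (KOH, EtOH, rt) comes back to the route at 14.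

Step 7. The second borylation may stall, or protodebromination and protodeboronation may compete, so that mono-hydroxylated material accumulates. The fallback sets out from 16. Palladium-catalysed C–O coupling with benzyl alcohol (tBuBrettPhos Pd G3, Cs2CO3, toluene, 90 °C) should give 2-[3,5-bis(benzyloxy)-4-methoxyphenyl]-3,5,6,7,8-pentamethoxy-4H-chromen-4-one F2. Hydrogenolysis of F2 (H2, Pd/C, EtOAc/MeOH, rt) comes back to the route at 18.

Step 6. α-Iodination of the α-alkoxy ketone may be slow so that the oxidation stalls after ring closure, or HI at 130 °C may cleave the C5 methyl ether. The fallback sets out from 14 and separates ring closure from oxidation. Oxa-Michael closure with NaOAc in refluxing EtOH should give 15, which is isolated here. Dehydrogenation of 15 by hydride abstraction with DDQ in refluxing 1,4-dioxane comes back to the route at 16. This fallback makes no compound outside the list (F0).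

**Further compounds**
F1 | step 5 | 1-(2-hydroxy-3,4,5,6-tetramethoxyphenyl)-2-methoxyethan-1-one | COCC(=O)c1c(O)c(OC)c(OC)c(OC)c1OC
F2 | step 7 | 2-[3,5-bis(benzyloxy)-4-methoxyphenyl]-3,5,6,7,8-pentamethoxy-4H-chromen-4-one | COc1c(OCc2ccccc2)cc(-c2oc3c(OC)c(OC)c(OC)c(OC)c3c(=O)c2OC)cc1OCc1ccccc1
F0 | step 6 | none | none
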